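**Plan**

Numbering follows the germacranolide skeleton: C1 ketone, C2=C3 enol ether, C4=C5 with C15H2OH on C4, C6 lactone carbinol, C7, C8 ester carbinol, C9, C10 quaternary (ring O, C14H3), C11(=C13H2)–C12 lactone carbonyl. Retrosynthetic cuts, in order: O15–Si; C5–C6 together with O6–C12; O8–methacryloyl; C7–C8; the furanone ring (O10–C3, C2–C3); C9–C10.
Forward: the 3(2H)-furanone is built first from an α-silyloxy methyl ketone (C1, C2, C8–C10) and a (Z)-β-iodo enal (C3–C5, C15). C8 is then turned into an aldehyde and receives C6, C7 and C11–C13 by a 2-(alkoxycarbonyl)allylation. After methacrylation and oxidation of C6 to the aldehyde, one organochromium event closes the nine-membered oxa-bridged ring (and with it the ten-membered carbocycle) and the γ-lactone.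
Enabling feature: the furanone ring (O–C10–C1–C2–C3) is a rigid 1,3-bridge between C10 and C3, and the Z C4=C5 bond turns C5 toward C6, so the ring C3–C4–C5–C6–C7–C8–C9–C10–O lacks only the C5–C6 bond. The oxygen created at C6 lies γ to the C12 ester, so the lactone ring O6–C6–C7–C11–C12 closes in the same operation.
Stereochemistry: C10 from (R)-lactic acid by self-regeneration of stereocentres; the Z alkene from a β-iodo Morita–Baylis–Hillman reaction; C7 and C8 together from a ligand-controlled, syn-selective allylchromium addition; C6 from the ring closure under control of C7.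

Key step: step 20

Assumption: in step 16 the (S,S) antipode of the carbazole bis(oxazoline) ligand is taken to be the one that delivers the 8R carbinol; if the sense is opposite, the (R,R) ligand is used.

**Route**

Step 1
Reactants: 1 (R)-lactic acid
Product: 2 cis-(2R,5R)-dioxolanone
Conditions: pivaldehyde, TsOH·H2O (cat.), pentane, reflux, Dean–Stark; crystallization of the cis isomer
Reagents that add atoms: pivaldehyde, CC(C)(C)C=O
Why: Acid-catalysed acetalization of the α-hydroxy acid should give the thermodynamically preferred cis-dioxolanone, which stores the lactate configuration at the acetal carbon.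

Step 2
Reactants: 2 cis-(2R,5R)-dioxolanone
Product: 3 (2R,5S)-5-allyl dioxolanone
Conditions: LiN(i-Pr)2, THF, −78 °C; allyl bromide, −78 to −30 °C
Reagents that add atoms: allyl bromide, C=CCBr
Why: Enolate alkylation (self-regeneration of stereocentres) should place the allyl group anti to the tert-butyl group, which sets C10 with overall retention.

Step 3
Reactants: 3 (2R,5S)-5-allyl dioxolanone
Product: 4 (S)-2-hydroxy-2-methylpent-4-enoic acid
Conditions: LiOH, THF/H2O, rt; then 1 M HCl
Reagents that add atoms: lithium hydroxide, [Li+].[OH-]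
Why: Saponification of the acetal ester opens the ring and the hemiacetal loses pivaldehyde, leaving the quaternary centre untouched.

Step 4
Reactants: 4 (S)-2-hydroxy-2-methylpent-4-enoic acid
Product: 5 (S)-3-hydroxy-3-methylhex-5-en-2-one
Conditions: MeLi (3.3 equiv), Et2O, 0 °C to rt; inverse quench into cold aq. NH4Cl
Reagents that add atoms: methyllithium, [Li]C
Why: Addition of an organolithium to the lithium carboxylate gives a gem-diolate that is stable until the quench, so the methyl ketone is released only on work-up (ketone synthesis from a carboxylic acid).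

Step 5
Reactants: 5 (S)-3-hydroxy-3-methylhex-5-en-2-one
Product: 6 (S)-3-methyl-3-(trimethylsilyloxy)hex-5-en-2-one
Conditions: TMSCl, imidazole, DMF, 0 °C
Reagents that add atoms: chlorotrimethylsilane, C[Si](C)(C)Cl
Why: Silylation of the tertiary alcohol masks the hydroxyl for the enolate chemistry and is removed by the acid of step 12.

Step 6
Reactants: 7 ethyl propiolate
Product: 8 ethyl (Z)-2-(hydroxymethyl)-3-iodoacrylate
Conditions: MgI2 (1.2 equiv), monomeric CH2O, CH2Cl2, 0 °C, dark
Reagents that add atoms: formaldehyde, C=O; magnesium diiodide, [Mg+2].[I-].[I-]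
Why: In the β-iodo Morita–Baylis–Hillman (halo-aldol) reaction, iodide adds to the ynoate and the β-iodo allenolate takes up formaldehyde anti to iodine, so iodine should end cis to the ester (Z) under kinetic control.

Step 7
Reactants: 8 ethyl (Z)-2-(hydroxymethyl)-3-iodoacrylate
Product: 9 TBDPS ether of 8
Conditions: TBDPSCl, imidazole, CH2Cl2, 0 °C
Reagents that add atoms: tert-butylchlorodiphenylsilane, CC(C)(C)[Si](Cl)(c1ccccc1)c1ccccc1
Why: Silylation of the primary alcohol fixes the difference between C15 (protected) and C3 (ester) and gives an ether that survives the acid of step 12.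

Step 8
Reactants: 9 TBDPS ether of 8
Product: 10 (E)-2-(silyloxymethyl)-3-iodoprop-2-en-1-ol
Conditions: i-Bu2AlH (2.2 equiv), CH2Cl2, −78 °C; potassium sodium tartrate work-up
Reagents that add atoms: none
Why: 1,2-Reduction of the enoate by the aluminium hydride leaves the vinyl iodide and the alkene geometry intact.

Step 9
Reactants: 10 (E)-2-(silyloxymethyl)-3-iodoprop-2-en-1-ol
Product: 11 (Z)-2-(silyloxymethyl)-3-iodoprop-2-enal
Conditions: MnO2 (excess), CH2Cl2, rt, dark
Reagents that add atoms: none
Why: Allylic oxidation with MnO2 is neutral and should not isomerize the β-iodo enal.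

Step 10
Reactants: 6 (S)-3-methyl-3-(trimethylsilyloxy)hex-5-en-2-one; 11 (Z)-2-(silyloxymethyl)-3-iodoprop-2-enal
Product: 12 β-hydroxy ketone (both C3 epimers)
Conditions: LiN(i-Pr)2, THF, −78 °C; then 11, −78 °C; aq. NH4Cl
Reagents that add atoms: none
Why: The kinetic lithium enolate, which can form only at the methyl group, should add 1,2 to the enal (aldol addition) and forms the C2–C3 bond; the new carbinol centre is removed in step 11.

Step 11
Reactants: 12 β-hydroxy ketone
Product: 13 1,3-diketone
Conditions: Dess–Martin periodinane, NaHCO3, CH2Cl2, rt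
Reagents that add atoms: none
Why: Dess–Martin oxidation converts β-hydroxy ketones into 1,3-diketones under buffered, non-nucleophilic conditions.

Step 12
Reactants: 13 1,3-diketone
Product: 14 (S)-2-allyl-5-(iodovinyl)furan-3(2H)-one
Conditions: TsOH·H2O (0.2 equiv), wet CH2Cl2, rt
Reagents that add atoms: none
Why: Acid removes the trimethylsilyl group, the C10 hydroxyl adds to the C3 carbonyl and water is lost (cyclodehydration of an α′-hydroxy 1,3-diketone to a 3(2H)-furanone); the non-nucleophilic acid avoids halide exchange at C5 and the TBDPS ether should survive.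

Step 13
Reactants: 14 (S)-2-allyl-5-(iodovinyl)furan-3(2H)-one
Product: 16 furanone acetaldehyde, via vicinal diol 15 (not isolated)
Conditions: OsO4 (2 mol%), NaIO4, 2,6-lutidine, dioxane/H2O (3:1), rt; product used crude
Reagents that add atoms: osmium tetroxide, O=[Os](=O)(=O)=O; sodium periodate, [Na+].[O-]I(=O)(=O)=O
Why: In the Lemieux–Johnson oxidative cleavage the isolated monosubstituted alkene should react well before the conjugated, electron-poor C2=C3 and C4=C5 bonds.

Step 14
Reactants: 17 methyl acrylate; 18 (tert-butyldimethylsilyloxy)acetaldehyde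
Product: 19 Morita–Baylis–Hillman alcohol (racemic)
Conditions: DABCO (0.5 equiv), neat, rt
Reagents that add atoms: none
Why: The Morita–Baylis–Hillman reaction joins the acrylate α-carbon (C11) to the aldehyde carbon (C7); the carbinol centre is removed in step 15.

Step 15
Reactants: 19 Morita–Baylis–Hillman alcohol
Product: 20 methyl (Z)-2-(bromomethyl)-4-(silyloxy)but-2-enoate
Conditions: NBS, Me2S, CH2Cl2, 0 °C to rt
Reagents that add atoms: N-bromosuccinimide, O=C1CCC(=O)N1Br
Why: Activation of the alcohol as an alkoxysulfonium salt and SN2′ attack of bromide give the rearranged allylic bromide as the thermodynamically preferred isomer, with CH2OTBS cis to CH2Br.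

Step 16
Reactants: 16 furanone acetaldehyde; 20 methyl (Z)-2-(bromomethyl)-4-(silyloxy)but-2-enoate
Product: 22 syn-hydroxy ester (7S,8R,10S), via trimethylsilyl ether 21 (not isolated)
Conditions: CrCl2 (10 mol%), (S,S)-3,6-di-tert-butyl-1,8-bis(4-isopropyl-4,5-dihydrooxazol-2-yl)-9H-carbazole (12 mol%), i-Pr2NEt (30 mol%), Mn powder, TMSCl, THF, rt; then citric acid, MeOH, 0 °C
Reagents that add atoms: none
Why: In this catalytic asymmetric Nozaki–Hiyama 2-(alkoxycarbonyl)allylation the allylchromium adds through its γ-carbon (C7) in a closed chair with CH2OTBS axial, which should give the syn C7/C8 pair, while the ligand selects the aldehyde face (8R); without nickel the alkenyl iodide is not touched by divalent chromium.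

Step 17
Reactants: 22 syn-hydroxy ester
Product: 23 C8 methacrylate
Conditions: methacrylic anhydride, i-Pr2NEt, DMAP (0.1 equiv), CH2Cl2, 0 °C
Reagents that add atoms: methacrylic anhydride, C=C(C)C(=O)OC(=O)C(C)=C
Why: Acyl transfer to the only free hydroxyl installs the ester of the target and removes the risk of lactonization through O8.

Step 18
Reactants: 23 C8 methacrylate
Product: 24 C6 primary alcohol
Conditions: HF·pyridine, pyridine, THF, 0 °C
Reagents that add atoms: none
Why: Buffered fluoride should cleave the primary TBS ether much faster than the TBDPS ether, and the cold, buffered medium keeps the hydroxy ester from lactonizing.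

Step 19
Reactants: 24 C6 primary alcohol
Product: 25 C6 aldehyde (7R,8R,10S)
Conditions: Dess–Martin periodinane, NaHCO3, CH2Cl2, 0 °C; used at once
Reagents that add atoms: none
Why: Buffered Dess–Martin oxidation gives the aldehyde without base, which protects the acidic C7–H from epimerization and the β-methacrylate from E1cB loss.

Step 20
Reactants: 25 C6 aldehyde
Product: 27 15-O-TBDPS macrolactone, via macrocyclic hydroxy ester 26 (not isolated)
Conditions: CrCl2 (10 equiv), NiCl2 (0.1 equiv), DMSO/THF (3:1), rt, syringe-pump addition to 2 mM, dark; then 40 °C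
Reagents that add atoms: none
Why: NiCl2 is reduced by CrCl2 to zerovalent nickel, which inserts into the C5–I bond; transmetalation gives the (Z)-alkenyl trivalent chromium species with retention, this adds to the C6 aldehyde through a chromium-bound four-centre transition state, and the chromium alkoxide at O6 then attacks the C12 methyl ester and expels methoxide (Nozaki–Hiyama–Kishi reaction followed by lactonization). The closest known reaction type is the Nozaki–Hiyama–Kishi macrocyclization of alkenyl and heteroaryl halides onto aldehydes, which includes closures of nine-membered rings bridged across the 2,5-positions of a five-membered oxygen heterocycle. The nine-membered ring C3–C4–C5–C6–C7–C8–C9–C10–O (and the ten-membered carbocycle C1–C10) closes in the exo-trig mode at the aldehyde (9-exo-trig), and the γ-lactone O6–C6–C7–C11–C12 closes 5-exo-trig at the ester. C6 is set under substrate control by C7: the acrylate branch lies anti to the forming bond and the ring carbon C8 sits on the side of the Bürgi–Dunitz approach, away from the carbonyl oxygen, which should lead to the 6R alkoxide and hence the trans-fused lactone. The step needs selectivity for the aldehyde over the furanone ketone, the esters and the acrylate acceptors (secured by the carbonyl selectivity and low basicity of organochromium reagents), retention of the Z geometry, and ring closure over oligomerization, which the rigid furanone bridge and slow addition at high dilution favour.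

Step 21
Reactants: 27 15-O-TBDPS macrolactone
Product: 28 target
Conditions: HF·pyridine, THF, 0 °C to rt
Reagents that add atoms: none
Why: Acidic fluoride removes the primary allylic silyl ether without base, so the α-methylene lactone, the methacrylate and the dienone are not exposed to nucleophiles.

**Compound list**

1 | (R)-lactic acid | C[C@@H](O)C(=O)O | starting material
2 | cis-(2R,5R)-2-tert-butyl-5-methyl-1,3-dioxolan-4-one | C[C@H]1O[C@@H](C(C)(C)C)OC1=O | intermediate
3 | (2R,5S)-5-allyl-2-tert-butyl-5-methyl-1,3-dioxolan-4-one | C[C@@]1(CC=C)O[C@@H](C(C)(C)C)OC1=O | intermediate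
4 | (S)-2-hydroxy-2-methylpent-4-enoic acid | C=CC[C@](C)(O)C(=O)O | intermediate
5 | (S)-3-hydroxy-3-methylhex-5-en-2-one | C=CC[C@](C)(O)C(C)=O | intermediate
6 | (S)-3-methyl-3-(trimethylsilyloxy)hex-5-en-2-one | C=CC[C@](C)(O[Si](C)(C)C)C(C)=O | intermediate
7 | ethyl propiolate | C#CC(=O)OCC | starting material
8 | ethyl (Z)-2-(hydroxymethyl)-3-iodoacrylate (iodine cis to the ester) | CCOC(=O)/C(CO)=C\I | intermediate
9 | ethyl (Z)-2-[(tert-butyldiphenylsilyloxy)methyl]-3-iodoacrylate | CCOC(=O)/C(CO[Si](c1ccccc1)(c1ccccc1)C(C)(C)C)=C\I | intermediate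
10 | (E)-2-[(tert-butyldiphenylsilyloxy)methyl]-3-iodoprop-2-en-1-ol (iodine cis to the free CH2OH) | OC/C(CO[Si](c1ccccc1)(c1ccccc1)C(C)(C)C)=C\I | intermediate
11 | (Z)-2-[(tert-butyldiphenylsilyloxy)methyl]-3-iodoprop-2-enal (iodine cis to CHO) | O=C/C(CO[Si](c1ccccc1)(c1ccccc1)C(C)(C)C)=C\I | intermediate
12 | (1Z,6S)-2-[(tert-butyldiphenylsilyloxy)methyl]-3-hydroxy-1-iodo-6-methyl-6-(trimethylsilyloxy)nona-1,8-dien-5-one (both C3 epimers) | C=CC[C@](C)(O[Si](C)(C)C)C(=O)CC(O)/C(CO[Si](c1ccccc1)(c1ccccc1)C(C)(C)C)=C\I | intermediate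
13 | (1Z,6S)-2-[(tert-butyldiphenylsilyloxy)methyl]-1-iodo-6-methyl-6-(trimethylsilyloxy)nona-1,8-diene-3,5-dione | C=CC[C@](C)(O[Si](C)(C)C)C(=O)CC(=O)/C(CO[Si](c1ccccc1)(c1ccccc1)C(C)(C)C)=C\I | intermediate
14 | (S)-2-allyl-5-{(Z)-1-[(tert-butyldiphenylsilyloxy)methyl]-2-iodovinyl}-2-methylfuran-3(2H)-one | C=CC[C@]1(C)OC(=CC1=O)/C(CO[Si](c1ccccc1)(c1ccccc1)C(C)(C)C)=C\I | intermediate
15 | (2S)-5-{(Z)-1-[(tert-butyldiphenylsilyloxy)methyl]-2-iodovinyl}-2-(2,3-dihydroxypropyl)-2-methylfuran-3(2H)-one (both carbinol epimers) | OCC(O)C[C@]1(C)OC(=CC1=O)/C(CO[Si](c1ccccc1)(c1ccccc1)C(C)(C)C)=C\I | intermediate (not isolated)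
16 | 2-[(S)-5-{(Z)-1-[(tert-butyldiphenylsilyloxy)methyl]-2-iodovinyl}-2-methyl-3-oxo-2,3-dihydrofuran-2-yl]acetaldehyde | O=CC[C@]1(C)OC(=CC1=O)/C(CO[Si](c1ccccc1)(c1ccccc1)C(C)(C)C)=C\I | intermediate
17 | methyl acrylate | C=CC(=O)OC | starting material
18 | (tert-butyldimethylsilyloxy)acetaldehyde | CC(C)(C)[Si](C)(C)OCC=O | starting material
19 | methyl 2-[2-(tert-butyldimethylsilyloxy)-1-hydroxyethyl]acrylate (racemic) | C=C(C(=O)OC)C(O)CO[Si](C)(C)C(C)(C)C | intermediate
20 | methyl (Z)-2-(bromomethyl)-4-(tert-butyldimethylsilyloxy)but-2-enoate (CH2OTBS cis to CH2Br) | COC(=O)/C(CBr)=C/CO[Si](C)(C)C(C)(C)C | intermediate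
21 | 4-O-trimethylsilyl ether of 22 | COC(=O)C(=C)[C@@H](CO[Si](C)(C)C(C)(C)C)[C@H](O[Si](C)(C)C)C[C@]1(C)OC(=CC1=O)/C(CO[Si](c2ccccc2)(c2ccccc2)C(C)(C)C)=C\I | intermediate (not isolated)
22 | methyl (3S,4R)-3-[(tert-butyldimethylsilyloxy)methyl]-4-hydroxy-2-methylidene-5-[(S)-5-{(Z)-1-[(tert-butyldiphenylsilyloxy)methyl]-2-iodovinyl}-2-methyl-3-oxo-2,3-dihydrofuran-2-yl]pentanoate (7S,8R,10S in target numbering) | COC(=O)C(=C)[C@@H](CO[Si](C)(C)C(C)(C)C)[C@H](O)C[C@]1(C)OC(=CC1=O)/C(CO[Si](c2ccccc2)(c2ccccc2)C(C)(C)C)=C\I | intermediate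
23 | 4-O-methacrylate of 22 | COC(=O)C(=C)[C@@H](CO[Si](C)(C)C(C)(C)C)[C@H](OC(=O)C(C)=C)C[C@]1(C)OC(=CC1=O)/C(CO[Si](c2ccccc2)(c2ccccc2)C(C)(C)C)=C\I | intermediate
24 | methyl (3S,4R)-3-(hydroxymethyl)-4-(methacryloyloxy)-2-methylidene-5-[(S)-5-{(Z)-1-[(tert-butyldiphenylsilyloxy)methyl]-2-iodovinyl}-2-methyl-3-oxo-2,3-dihydrofuran-2-yl]pentanoate | COC(=O)C(=C)[C@@H](CO)[C@H](OC(=O)C(C)=C)C[C@]1(C)OC(=CC1=O)/C(CO[Si](c2ccccc2)(c2ccccc2)C(C)(C)C)=C\I | intermediate
25 | methyl (3R,4R)-3-formyl-4-(methacryloyloxy)-2-methylidene-5-[(S)-5-{(Z)-1-[(tert-butyldiphenylsilyloxy)methyl]-2-iodovinyl}-2-methyl-3-oxo-2,3-dihydrofuran-2-yl]pentanoate | COC(=O)C(=C)[C@@H](C=O)[C@H](OC(=O)C(C)=C)C[C@]1(C)OC(=CC1=O)/C(CO[Si](c2ccccc2)(c2ccccc2)C(C)(C)C)=C\I | intermediate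
26 | macrocyclic hydroxy ester: furanone-bridged nine-membered ring with free 6-OH, methyl acrylate branch on C7, 8-O-methacrylate, 15-O-TBDPS (6R,7S,8R,10S in target numbering) | COC(=O)C(=C)[C@@H]1[C@H](OC(=O)C(C)=C)C[C@]2(C)OC(=CC2=O)/C(CO[Si](c3ccccc3)(c3ccccc3)C(C)(C)C)=C\[C@H]1O | intermediate (not isolated)
27 | 15-O-tert-butyldiphenylsilyl ether of the target (6R,7R,8R,10S) | C=C(C)C(=O)O[C@@H]1C[C@]2(C)OC(=CC2=O)/C(CO[Si](c3ccccc3)(c3ccccc3)C(C)(C)C)=C\[C@H]2OC(=O)C(=C)[C@@H]21 | intermediate
28 | target CNP0180483.4 (6R,7R,8R,10S; 4Z) | C=C(C)C(=O)O[C@@H]1C[C@]2(C)OC(=CC2=O)/C(CO)=C\[C@H]2OC(=O)C(=C)[C@@H]21 | target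

**Count and risks**

Total steps: 21. Longest linear sequence: 15 (steps 1–5, 10–13, 16–21).

Step 20 (ring closure). What may go wrong: the alkenylchromium may add intermolecularly because the nine-membered transition state is strained; the labile aldehyde may epimerize at C7 or lose methacrylate before it is captured; and the facial selectivity at C6 may be poor. Fallback (boron and rhodium in place of chromium, with the option of ligand control at C6): setting out from 24, Miyaura borylation (B2pin2, PdCl2(dppf), KOAc, dioxane, 60 °C) would give the (Z)-alkenyl pinacolboronate alcohol F1. Dess–Martin oxidation would give the boronate aldehyde F2. A rhodium-catalysed intramolecular 1,2-addition of the alkenylboron to the aldehyde ([Rh(OH)(cod)]2, or its chiral-diene analogue to impose the C6 configuration; dioxane/H2O, 2 mM, 40 °C) should then form the same C5–C6 bond and give 26, which lactonizes as in step 20. The sequence comes back to the route at 27.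

Step 16 (allylation). What may go wrong: insufficient syn/anti or facial selectivity; elimination of the furanone oxygen from the β-position of aldehyde 16 under the additives; or early lactonization through O8. Fallback (stereospecific allylboration in place of the allylchromium): setting out from 19, acetylation (Ac2O, DMAP, Et3N) gives the allylic acetate F3. Palladium-catalysed borylation (B2pin2, Pd2(dba)3, toluene/DMSO, rt) gives the rearranged allylboronate F4, with CH2OTBS cis to CH2B. Addition of F4 to 16 with a chiral phosphoric acid (the TRIP enantiomer that furnishes the 8R carbinol, toluene, 4 Å sieves, rt) should pass through a closed chair, which fixes the syn relation while the acid selects the aldehyde face. Hydrolytic work-up gives 22, where the route is rejoined.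

Step 6 (β-iodo Morita–Baylis–Hillman reaction). What may go wrong: Z to E equilibration of the β-iodoacrylate by reversible addition of iodide, or polymerization of formaldehyde before it is captured. Fallback (the alkene geometry is discarded and recreated by steric differentiation): setting out from 8 as any E/Z mixture, reduction with i-Bu2AlH (3.3 equiv, CH2Cl2, −78 °C) gives 2-(iodomethylene)propane-1,3-diol F5, the same diol from either isomer. Monosilylation with TBDPSCl (1.0 equiv, imidazole, CH2Cl2, −40 °C) should occur at the less hindered hydroxymethyl trans to iodine and gives 10, where the route is rejoined.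

**Further compounds**

F1 | step 20 | methyl (3S,4R)-3-(hydroxymethyl)-4-(methacryloyloxy)-2-methylidene-5-[(S)-5-{(Z)-1-[(tert-butyldiphenylsilyloxy)methyl]-2-(4,4,5,5-tetramethyl-1,3,2-dioxaborolan-2-yl)vinyl}-2-methyl-3-oxo-2,3-dihydrofuran-2-yl]pentanoate | COC(=O)C(=C)[C@@H](CO)[C@H](OC(=O)C(C)=C)C[C@]1(C)OC(=CC1=O)/C(CO[Si](c2ccccc2)(c2ccccc2)C(C)(C)C)=C\B1OC(C)(C)C(C)(C)O1
F2 | step 20 | methyl (3R,4R)-3-formyl-4-(methacryloyloxy)-2-methylidene-5-[(S)-5-{(Z)-1-[(tert-butyldiphenylsilyloxy)methyl]-2-(4,4,5,5-tetramethyl-1,3,2-dioxaborolan-2-yl)vinyl}-2-methyl-3-oxo-2,3-dihydrofuran-2-yl]pentanoate | COC(=O)C(=C)[C@@H](C=O)[C@H](OC(=O)C(C)=C)C[C@]1(C)OC(=CC1=O)/C(CO[Si](c2ccccc2)(c2ccccc2)C(C)(C)C)=C\B1OC(C)(C)C(C)(C)O1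
F3 | step 16 | methyl 2-[1-acetoxy-2-(tert-butyldimethylsilyloxy)ethyl]acrylate | C=C(C(=O)OC)C(OC(C)=O)CO[Si](C)(C)C(C)(C)C
F4 | step 16 | methyl (E)-4-(tert-butyldimethylsilyloxy)-2-[(4,4,5,5-tetramethyl-1,3,2-dioxaborolan-2-yl)methyl]but-2-enoate | COC(=O)/C(CB1OC(C)(C)C(C)(C)O1)=C/CO[Si](C)(C)C(C)(C)C
F5 | step 6 | 2-(iodomethylene)propane-1,3-diol | OCC(=CI)CO
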